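**Plan**

- Retrosynthesis: the exocyclic C3=CH bond is returned to a saturated 3-benzyl lactone, O1–C2 is opened to a methyl arylacetate, and the C3a–C3 bond is traced by a 1,2-aryl shift to an aryl ketone. The two ring–C(=O)CH2 bonds of the resulting mirror-symmetric diketone are then cut together, leaving a dialdehyde and two molecules of styrene.
- Enabling feature: C5 and C3a of the benzofuranone lie on either side of the C4 methoxy carbon and each has an oxygen on its outer side (C6–OH, C7a–O1). The 3-phenylpropanoyl group on C5 and the atoms C2, C3, benzylidene CH and phenyl are the same three-carbon-plus-phenyl unit, so the benzene ring hides a mirror plane through C4 and C7.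
- Forward order: the fully substituted benzene ring is prepared from 3,4,5-trihydroxybenzaldehyde (steps 1–6) and both chains are joined at once (step 7). One acyl group is rearranged (step 9), the lactone ring, the only ring formed, closes after hydrogenolysis (step 10), and the benzylidene is unveiled last (step 11).
- Stereochemistry: the only stereo-element is the Z alkene, set in step 11 under thermodynamic control (phenyl turned away from the C4 methoxy group, towards the lactone carbonyl). The C3 centre of the late intermediates is racemic and is erased.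

Key step: step 7

Remark: the target SMILES is read as the Z alkene (phenyl cis to the lactone carbonyl C2); compounds 15–18, which carry the future C3 as an sp3 centre, are racemic.

**Route**

Step 1
Reactants: 1 3,4,5-trihydroxybenzaldehyde; 2 benzyl bromide
Product: 3 3,4,5-tris(benzyloxy)benzaldehyde
Conditions: BnBr (3.3 equiv), K2CO3, DMF, 60 °C, N2
Reagents that add atoms: benzyl bromide (2), BrCc1ccccc1
Why: Williamson etherification of all three phenoxides with benzyl bromide under K2CO3 in DMF is standard for pyrogallol-type aldehydes and leaves the formyl group untouched.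

Step 2
Reactants: 3 3,4,5-tris(benzyloxy)benzaldehyde
Product: 5 3,4,5-tris(benzyloxy)phenol, via aryl formate 4 (not isolated)
Conditions: mCPBA, CH2Cl2, 0 °C to rt; aq. NaHCO3 wash; then K2CO3 (cat.), MeOH, rt
Reagents that add atoms: 3-chloroperoxybenzoic acid (mCPBA), O=C(OO)c1cccc(Cl)c1
Why: Baeyer–Villiger (Dakin-type) oxidation, in which the electron-rich aryl group with its para benzyloxy donor migrates in the Criegee adduct to give formate 4, which catalytic carbonate in methanol transesterifies to the free phenol.

Step 3
Reactants: 5 3,4,5-tris(benzyloxy)phenol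
Product: 6 1,2,3-tris(benzyloxy)-5-methoxybenzene
Conditions: MeI, K2CO3, acetone, reflux
Reagents that add atoms: iodomethane, CI
Why: Williamson O-methylation of the only free phenol fixes the oxygen that becomes the C4 methoxy group of the target.

Step 4
Reactants: 6 1,2,3-tris(benzyloxy)-5-methoxybenzene
Product: 7 1,2,3-tris(benzyloxy)-4,6-dibromo-5-methoxybenzene
Conditions: NBS (2.1 equiv), MeCN, 0 °C to rt
Reagents that add atoms: N-bromosuccinimide, O=C1CCC(=O)N1Br
Why: Electrophilic aromatic bromination at the only two free ring positions, which are equivalent and each activated by an ortho methoxy, an ortho benzyloxy and a para benzyloxy group.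

Step 5
Reactants: 7 1,2,3-tris(benzyloxy)-4,6-dibromo-5-methoxybenzene
Product: 9 4,5,6-tris(benzyloxy)-2-methoxybenzene-1,3-dicarbaldehyde, via dilithio arene 8 (not isolated)
Conditions: n-BuLi (2.3 equiv), THF, −78 °C; DMF, −78 °C to 0 °C; 1 M HCl
Reagents that add atoms: N,N-dimethylformamide, CN(C)C=O
Why: Two-fold bromine–lithium exchange, faster at −78 °C than benzylic deprotonation and assisted by the flanking alkoxy groups, followed by Bouveault-type formylation of aryllithium 8 with DMF and acid collapse of the hemiaminal adducts.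

Step 6
Reactants: 9 4,5,6-tris(benzyloxy)-2-methoxybenzene-1,3-dicarbaldehyde
Product: 10 5-(benzyloxy)-4,6-dihydroxy-2-methoxybenzene-1,3-dicarbaldehyde
Conditions: MgBr2·OEt2 (3 equiv), toluene/Et2O, 70 °C; 1 M HCl
Reagents that add atoms: none
Why: Chelation-controlled ether cleavage, in which magnesium bridged between a formyl oxygen and the neighbouring benzyloxy oxygen lets bromide attack the benzylic carbon, so that only the two benzyl ethers ortho to a carbonyl should be lost while the central benzyl ether (no carbonyl neighbour) and the methyl ether (a much poorer electrophile, and shielded once both aldehydes are held as magnesium phenoxide chelates) survive.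

Step 7
Reactants: 10 5-(benzyloxy)-4,6-dihydroxy-2-methoxybenzene-1,3-dicarbaldehyde; 11 styrene
Product: 13 1,1'-[5-(benzyloxy)-4,6-dihydroxy-2-methoxy-1,3-phenylene]bis(3-phenylpropan-1-one), via mono-ketone aldehyde 12 (not isolated)
Conditions: [Rh(cod)Cl]2 (5 mol %), Fe(C5H4PPh2)2 (dppf, 10 mol %), Na2CO3 (20 mol %), styrene (6 equiv), toluene, 100 °C, Ar
Reagents that add atoms: styrene (11), C=Cc1ccccc1
Why: Under carbonate the phenoxide ortho to each formyl group binds monovalent rhodium, oxidative addition of the formyl C–H bond gives a five-membered acyl(hydrido) chelate of trivalent rhodium, styrene inserts into the Rh–H bond and C–C reductive elimination releases the ketone and monovalent rhodium, the cycle then repeating at the second formyl group of 12. The closest known reaction type is the rhodium-catalysed intermolecular hydroacylation of alkenes with salicylaldehydes, used here twice on one ring. No ring is closed and no stereocentre is created. The step needs linear rather than branched addition to styrene, hydroacylation rather than decarbonylation, and complete conversion at both sites. Chelation by the ortho phenoxide holds each acyl rhodium against CO extrusion, while hydride insertion is reversible and reductive elimination from the crowded acyl centre (between the C2 methoxy group and the chelating oxygen) should be faster for the primary alkyl, a preference that the wide-bite-angle bisphosphine is chosen to reinforce and that is the variable to optimise. The mirror plane of 10 through C2 and C5 makes the two formyl groups equivalent and the ring has no free C–H bond, so no question of site selectivity arises.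

Step 8
Reactants: 13 1,1'-[5-(benzyloxy)-4,6-dihydroxy-2-methoxy-1,3-phenylene]bis(3-phenylpropan-1-one); 2 benzyl bromide
Product: 14 1,1'-[4,5,6-tris(benzyloxy)-2-methoxy-1,3-phenylene]bis(3-phenylpropan-1-one)
Conditions: BnBr (2.5 equiv), K2CO3, DMF, 60 °C
Reagents that add atoms: benzyl bromide (2), BrCc1ccccc1
Why: Williamson benzylation of the two hydrogen-bonded phenols, needed because free phenols would be oxidised by the iodine reagent of the next step and chosen so that all three protecting groups fall together later.

Step 9
Reactants: 14 1,1'-[4,5,6-tris(benzyloxy)-2-methoxy-1,3-phenylene]bis(3-phenylpropan-1-one)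
Product: 15 rac-methyl 3-phenyl-2-[2,3,4-tris(benzyloxy)-6-methoxy-5-(3-phenylpropanoyl)phenyl]propanoate
Conditions: PhI(OAc)2 (0.6 equiv), H2SO4 (cat.), HC(OMe)3, rt to 50 °C; recovered 14 resubmitted
Reagents that add atoms: trimethyl orthoformate, COC(OC)OC
Why: Oxidative 1,2-aryl migration of an alkyl aryl ketone with trivalent iodine in trimethyl orthoformate, in which the enol ether attacks PhI(OAc)2, the very electron-rich, fully substituted aryl group shifts to the α-carbon as iodobenzene departs and the dimethoxycarbenium ion collapses to the methyl ester; with the oxidant limiting the reaction should stop largely at one acyl group, either of which gives the same product because of the mirror symmetry of 14, and the new stereocentre is formed racemic.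

Step 10
Reactants: 15 rac-methyl 3-phenyl-2-[2,3,4-tris(benzyloxy)-6-methoxy-5-(3-phenylpropanoyl)phenyl]propanoate
Product: 17 rac-3-benzyl-6,7-dihydroxy-4-methoxy-5-(3-phenylpropanoyl)-1-benzofuran-2(3H)-one, via triol ester 16 (not isolated)
Conditions: H2 (1 atm), Pd/C, EtOAc/MeOH, rt; filter under Ar; TsOH·H2O (cat.), toluene, 80 °C
Reagents that add atoms: none
Why: Hydrogenolysis of the three benzyl ethers over Pd/C followed by acid-catalysed lactonisation, a 5-exo-trig acyl substitution by the only hydroxyl ortho to the arylacetate carbon, which thereby becomes O1 while the other two hydroxyls remain as the C6/C7 catechol; the stereocentre stays racemic.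

Step 11
Reactants: 17 rac-3-benzyl-6,7-dihydroxy-4-methoxy-5-(3-phenylpropanoyl)-1-benzofuran-2(3H)-one
Product: 20 (3Z)-3-benzylidene-6,7-dihydroxy-4-methoxy-5-(3-phenylpropanoyl)-1-benzofuran-2(3H)-one, via ortho-quinone 18 (not isolated), via quinone methide 19 (not isolated)
Conditions: Ag2O (1.05 equiv), MgSO4, CH2Cl2, rt, dark; then Et3N (5 mol %), rt
Reagents that add atoms: none
Why: Catechol-to-ortho-quinone oxidation by Ag2O followed by quinone/quinone-methide tautomerism, in which the C3 hydrogen (α to the lactone carbonyl and γ to the C7 carbonyl through C3a=C7a) moves to O7 to give 19 and a second proton shift from the benzylic CH2 to O6 restores the aromatic ring with the exocyclic double bond; the Z geometry is the thermodynamic one, since the E isomer would press the phenyl group against the C4 methoxy group.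

**Compound list**

1 | 3,4,5-trihydroxybenzaldehyde | O=Cc1cc(O)c(O)c(O)c1 | starting material
2 | benzyl bromide | BrCc1ccccc1 | starting material
3 | 3,4,5-tris(benzyloxy)benzaldehyde | O=Cc1cc(OCc2ccccc2)c(OCc2ccccc2)c(OCc2ccccc2)c1 | intermediate
4 | 3,4,5-tris(benzyloxy)phenyl formate | O=COc1cc(OCc2ccccc2)c(OCc2ccccc2)c(OCc2ccccc2)c1 | intermediate
5 | 3,4,5-tris(benzyloxy)phenol | Oc1cc(OCc2ccccc2)c(OCc2ccccc2)c(OCc2ccccc2)c1 | intermediate
6 | 1,2,3-tris(benzyloxy)-5-methoxybenzene | COc1cc(OCc2ccccc2)c(OCc2ccccc2)c(OCc2ccccc2)c1 | intermediate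
7 | 1,2,3-tris(benzyloxy)-4,6-dibromo-5-methoxybenzene | COc1c(Br)c(OCc2ccccc2)c(OCc2ccccc2)c(OCc2ccccc2)c1Br | intermediate
8 | [4,5,6-tris(benzyloxy)-2-methoxy-1,3-phenylene]dilithium | COc1c([Li])c(OCc2ccccc2)c(OCc2ccccc2)c(OCc2ccccc2)c1[Li] | intermediate
9 | 4,5,6-tris(benzyloxy)-2-methoxybenzene-1,3-dicarbaldehyde | COc1c(C=O)c(OCc2ccccc2)c(OCc2ccccc2)c(OCc2ccccc2)c1C=O | intermediate
10 | 5-(benzyloxy)-4,6-dihydroxy-2-methoxybenzene-1,3-dicarbaldehyde | COc1c(C=O)c(O)c(OCc2ccccc2)c(O)c1C=O | intermediate
11 | styrene | C=Cc1ccccc1 | starting material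
12 | 5-(benzyloxy)-4,6-dihydroxy-2-methoxy-3-(3-phenylpropanoyl)benzaldehyde | COc1c(C=O)c(O)c(OCc2ccccc2)c(O)c1C(=O)CCc1ccccc1 | intermediate
13 | 1,1'-[5-(benzyloxy)-4,6-dihydroxy-2-methoxy-1,3-phenylene]bis(3-phenylpropan-1-one) | COc1c(C(=O)CCc2ccccc2)c(O)c(OCc2ccccc2)c(O)c1C(=O)CCc1ccccc1 | intermediate
14 | 1,1'-[4,5,6-tris(benzyloxy)-2-methoxy-1,3-phenylene]bis(3-phenylpropan-1-one) | COc1c(C(=O)CCc2ccccc2)c(OCc2ccccc2)c(OCc2ccccc2)c(OCc2ccccc2)c1C(=O)CCc1ccccc1 | intermediate
15 | rac-methyl 3-phenyl-2-[2,3,4-tris(benzyloxy)-6-methoxy-5-(3-phenylpropanoyl)phenyl]propanoate | COC(=O)C(Cc1ccccc1)c1c(OC)c(C(=O)CCc2ccccc2)c(OCc2ccccc2)c(OCc2ccccc2)c1OCc1ccccc1 | intermediate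
16 | rac-methyl 3-phenyl-2-[2,3,4-trihydroxy-6-methoxy-5-(3-phenylpropanoyl)phenyl]propanoate | COC(=O)C(Cc1ccccc1)c1c(OC)c(C(=O)CCc2ccccc2)c(O)c(O)c1O | intermediate
17 | rac-3-benzyl-6,7-dihydroxy-4-methoxy-5-(3-phenylpropanoyl)-1-benzofuran-2(3H)-one | COc1c(C(=O)CCc2ccccc2)c(O)c(O)c2c1C(Cc1ccccc1)C(=O)O2 | intermediate
18 | rac-3-benzyl-4-methoxy-5-(3-phenylpropanoyl)-1-benzofuran-2,6,7(3H)-trione | COC1=C(C(=O)CCc2ccccc2)C(=O)C(=O)C2=C1C(Cc1ccccc1)C(=O)O2 | intermediate
19 | 3-benzyl-7-hydroxy-4-methoxy-5-(3-phenylpropanoyl)-1-benzofuran-2,6-dione (para-quinone methide tautomer) | COC1=C(C(=O)CCc2ccccc2)C(=O)C(O)=C2OC(=O)C(Cc3ccccc3)=C12 | intermediate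
20 | (3Z)-3-benzylidene-6,7-dihydroxy-4-methoxy-5-(3-phenylpropanoyl)-1-benzofuran-2(3H)-one | COc1c(C(=O)CCc2ccccc2)c(O)c(O)c2c1/C(=C/c1ccccc1)C(=O)O2 | target

**Count and risks**

Total step count: 11. Longest linear sequence: 11 steps (1 to 20); benzyl bromide and styrene are commercial.

Steps most likely to fail:

1. Step 9. Enol ether formation at a carbonyl flanked by two ortho substituents may be slow, the α-iodanyl intermediate may be diverted to α-methoxylation instead of aryl migration, both acyl groups may rearrange, and the acid may strip benzyl ethers. The fallback sets out from 14 and separates enolisation from migration. α-Monobromination with PhNMe3Br3 (limiting amount, THF, 0 °C, unreacted 14 recovered) should give rac-2-bromo-3-phenyl-1-[2,3,4-tris(benzyloxy)-6-methoxy-5-(3-phenylpropanoyl)phenyl]propan-1-one F1. Silver-assisted ionisation of its C–Br bond (AgBF4, MeOH/HC(OMe)3, rt) should then drive the same 1,2-aryl shift through a phenonium ion and deliver ester 15, where the route is rejoined.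

2. Step 11. The product catechol may be oxidised further, the quinone methide may be captured by water or by a second catechol (hydration, dimerisation), and the alkene geometry may scramble. The fallback sets out from 17 and replaces phenol oxidation by enolate chemistry.
   - Silylation (TBSCl, imidazole, DMF) should give rac-3-benzyl-6,7-bis(tert-butyldimethylsilyloxy)-4-methoxy-5-(3-phenylpropanoyl)-1-benzofuran-2(3H)-one F2.
   - Deprotonation at C3, by far the most acidic C–H, with LiN(SiMe3)2 (1 equiv, THF, −78 °C) and trapping with PhSeBr should give rac-3-benzyl-6,7-bis(tert-butyldimethylsilyloxy)-4-methoxy-3-(phenylselanyl)-5-(3-phenylpropanoyl)-1-benzofuran-2(3H)-one F3.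
   - H2O2 oxidation and syn-elimination of the selenoxide, for which only the benzylic CH2 offers β-hydrogens, should give (3Z)-3-benzylidene-6,7-bis(tert-butyldimethylsilyloxy)-4-methoxy-5-(3-phenylpropanoyl)-1-benzofuran-2(3H)-one F4.
   - HF·pyridine (THF, 0 °C) should remove both silyl groups and return the route at 20.

3. Step 7. Styrene may insert in the branched sense, the second hydroacylation may stall at 12, or the acyl rhodium may lose CO. The fallback sets out from 9 and builds the same two carbonyl-to-methylene bonds by carbonyl addition. Two-fold addition of PhCH2CH2MgBr (THF, 0 °C) should give 1,1'-[4,5,6-tris(benzyloxy)-2-methoxy-1,3-phenylene]bis(3-phenylpropan-1-ol) F5 as a mixture of diastereomers. Dess–Martin oxidation (CH2Cl2, rt) should convert it into diketone 14, where the route is rejoined with steps 6 to 8 bypassed.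

**Further compounds**

F1 | step 9 | rac-2-bromo-3-phenyl-1-[2,3,4-tris(benzyloxy)-6-methoxy-5-(3-phenylpropanoyl)phenyl]propan-1-one | COc1c(C(=O)CCc2ccccc2)c(OCc2ccccc2)c(OCc2ccccc2)c(OCc2ccccc2)c1C(=O)C(Br)Cc1ccccc1
F2 | step 11 | rac-3-benzyl-6,7-bis(tert-butyldimethylsilyloxy)-4-methoxy-5-(3-phenylpropanoyl)-1-benzofuran-2(3H)-one | COc1c(C(=O)CCc2ccccc2)c(O[Si](C)(C)C(C)(C)C)c(O[Si](C)(C)C(C)(C)C)c2c1C(Cc1ccccc1)C(=O)O2
F3 | step 11 | rac-3-benzyl-6,7-bis(tert-butyldimethylsilyloxy)-4-methoxy-3-(phenylselanyl)-5-(3-phenylpropanoyl)-1-benzofuran-2(3H)-one | COc1c(C(=O)CCc2ccccc2)c(O[Si](C)(C)C(C)(C)C)c(O[Si](C)(C)C(C)(C)C)c2c1C(Cc1ccccc1)([Se]c1ccccc1)C(=O)O2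
F4 | step 11 | (3Z)-3-benzylidene-6,7-bis(tert-butyldimethylsilyloxy)-4-methoxy-5-(3-phenylpropanoyl)-1-benzofuran-2(3H)-one | COc1c(C(=O)CCc2ccccc2)c(O[Si](C)(C)C(C)(C)C)c(O[Si](C)(C)C(C)(C)C)c2c1/C(=C/c1ccccc1)C(=O)O2
F5 | step 7 | 1,1'-[4,5,6-tris(benzyloxy)-2-methoxy-1,3-phenylene]bis(3-phenylpropan-1-ol) | COc1c(C(O)CCc2ccccc2)c(OCc2ccccc2)c(OCc2ccccc2)c(OCc2ccccc2)c1C(O)CCc1ccccc1
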